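The runs were generated by integration with constants of no real substance; scatter was added.

Amounts in these flasks are counted in percent of the substrate charged, and what matters is how much of it has gone by a given hour.

in all of them: gas phase 200 mM (held)
- Wednesday's: substrate 1.5 M; run made earlier
- Sunday's: substrate 2.4 M; run made earlier
- flask: substrate 1.1 M; time 8.0 h

| run | time / h | product / % | substrate / % |
|---|---|---|---|
| Wednesday's | 0.500 | 8 | 93 |
| Wednesday's | 1.50 | 29 | 70 |
| Wednesday's | 3.00 | 51 | 45 |
| Wednesday's | 5.00 | 73 | 29 |
| Wednesday's | 6.00 | 77 | 22 |
| Sunday's | 0.500 | 9 | 93 |
| Sunday's | 1.50 | 23 | 75 |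
| Sunday's | 3.00 | 47 | 56 |
| Sunday's | 5.00 | 68 | 34 |
| Sunday's | 6.00 | 72 | 29 |

(readings scatter by 2 percentage points)

- how much product the flask holds at 8.0 h, in percent of the substrate charged
- how much substrate the flask holds at 8.0 h, in percent of the substrate charged
- concentration of dissolved gas at 8.0 h, in M

- at the start none of the gas phase is in solution

My reckoning treats the substrate curve as one decay. Its mean constant, a pseudo-first-order constant, is the natural logarithm of charged over remaining, divided by the time. Wednesday's last reading gives 0.252 h⁻¹. Replacing the curve by this mean puts Wednesday's run at 47.0% substrate at 3.00 h, where 45% was read, but at 88.2% at 0.500 h, where 93% was read, so of these two gaps in Wednesday's run the early one is larger.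

Two settings are turned from Wednesday's run. Time comes first: with that constant held, 8.0 h leaves 13.3% substrate by hand. The charge comes next: Sunday's run, at 2.4 M, reads a lower 0.206 h⁻¹. A straight line for the reciprocal constant against c(substrate) through both runs gives 0.280 h⁻¹ at 1.1 M, the mean constant of the flask. My estimate for the flask at 8.0 h is then 10.6% substrate. Wednesday's last readings sum to 99.0%, so I put product in the flask at 89.4%.

The forecast gives 11% substrate (7% to 16%), 89% product (84% to 93%) and 0.18 M dissolved gas (0.1 M to 0.2 M), reading that “apparent rate constant is therefore lower at higher loading”.

The flask gives 15.3% substrate, 84.7% product and 0.191 M dissolved gas, inside each of the forecast's ranges. The substrate stands 4.7 percentage points above the mean-constant figure.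

    dissolved gas ⇌ dormant form (K = 2.10, k = 0.00240 min⁻¹)
    substrate + dissolved gas ⇌ product (K = 36.0 M⁻¹, k = 0.0420 M⁻¹ min⁻¹)
    gas phase ⇌ dissolved gas, rate k3*(csat - [dissolved gas]) (kL = 0.0660 min⁻¹)

In the flask, substrate + dissolved gas and product have, both ways together, a relaxation half-life of 0.711 h at 8.00 h, short against the 8.0 h of the run. Left twice as long, the flask holds 12.4% substrate, and left ten times as long, 12.2%, so its substrate levels off, which a single decay with the mean constant does not do. The same flask read at 2.0 h gets 57.1% substrate from the mean constant, and the computed flask holds 57.4%.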